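The amounts came first when you asked me for a quick number and offered the hunch that target simply follows the reagent charged. That held at the low end: gamma, charged with 0.18 equiv, stood at 17.9% after 20.0 h, nearly all of what that charge allows, so there the reagent was the limiting reagent, whereas beta, with 2.8 equiv, stood at 90.3% after 40.0 h.

all flasks: substrate 0.40 M

| run | reagent | remark | time |
|---|---|---|---|
| gamma | 0.18 equiv | run made earlier |  |
| delta | 0.56 equiv | run made earlier |  |
| beta | 2.8 equiv | run made earlier |  |
| red | 2.40 equiv |  | 40 h |
| blue | 0.400 equiv |  | 40 h |
| grey | 0.900 equiv |  | 40 h |
| amber | 0.600 equiv |  | 40 h |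
| ochre | 1.80 equiv |  | 40 h |
| teal | 0.150 equiv |  | 40 h |

- gamma (time / h: target / %, substrate / %): 3.00: 16.5, 24.1; 6.00: 17.2, 13.9; 12.0: 17.7, 7.3; 20.0: 17.9, 4.7; 40.0: 17.2, 3.1
- delta (time / h: target / %, substrate / %): 4.00: 45.6, 12.5; 10.0: 48.8, 5.2; 20.0: 49.2, 3.4; 30.0: 49.5, 2.3; 40.0: 50.1, 1.8
- beta (time / h: target / %, substrate / %): 4.00: 89.9, 0.2; 10.0: 89.8, 0.6; 20.0: 89.7, 0.4; 30.0: 89.7, 0.2; 40.0: 90.3, 0

(each reading ± 0.3 percentage points)

1. ranking by amount of target, in percent of the substrate charged, from high to low, at 40 h (red / blue / grey / amber / ochre / teal)
2. the same order at 2.0 h (red / blue / grey / amber / ochre / teal)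
3. the amount of target, in percent of the substrate charged of the flask you put first, at 40 h
4. the amount of target, in percent of the substrate charged of the flask you put last, at 40 h

- the numbers in the tables scatter by 0.3 percentage points (one standard deviation)

So I worked with the fraction left out and not with the fraction made. At the last reading, 49.9% of the substrate in delta and 9.70% in beta had not become target, and multiplying each share by that run's equivalents of reagent gave 0.279 and 0.272. I took their mean, λ = 0.276, and called it the loss product, the share of substrate not made into target times the equivalents of reagent. Gamma gave 0.149, less than λ, so I used λ from delta's charge upward. For red it gave a loss of 11.5% and so a target of 88.5% at 40 h. For teal, below that range, I scaled the mean of gamma's last two readings per equivalent and reckoned 14.6%. Target rose with charge across the three runs, already at their first readings (16.5%, 45.6%, 89.9%), so I ranked the flasks by charge at both times.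

The forecast, from the same runs, said “yield rises monotonically with reagent at both times” and gave red > ochre > grey > amber > blue > teal at 40 h and red > ochre > grey > amber > blue > teal at 2.0 h, with 88% and 14.5%, a little below my two figures.

The flasks gave red > ochre > grey > amber > blue > teal at 40 h and red > ochre > grey > amber > blue > teal at 2.0 h, with 88.5% in red and 14.6% in teal.

    2 substrate → side product (k = 1.11 L mol⁻¹ h⁻¹)
    substrate + reagent → target (k = 4.55 L mol⁻¹ h⁻¹)
    2 reagent → self-condensation product (k = 0.504 L mol⁻¹ h⁻¹)

In red, 11.5% of the substrate had not become target, where λ had given 11.5%. The neighbouring flask is red with 6.00 equiv of reagent, and there λ gives a loss of 4.60% and a target of 95.4%. That flask reached 95.4% of target, and its side product, in which each unit counts as two of substrate, stood at 4.58% of the substrate charged after 40.0 h.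

(The data were computed on assumed constants, noise included.)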